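**Strategy.** Label the eight-membered ring a (C–OAc), b (CH2), c (CHMe), d/f (cyclopropane CH), g/h (butenolide α/β carbons), i (side-chain CH). Everything rests on disconnecting a–g: the h–i unit sitting between the carboxyl-bearing g and the oxygenated a is the signature of a terminal alkyne inserted into the keto–α-carbon bond of a six-membered β-keto ester. A single rhenium-catalysed step forms g–h and i–a, enlarges the ring by two carbons and leaves ester and CH2OSi cis on the tetrasubstituted g=h alkene for lactonisation. The precursor is a cyclopropane-fused cyclohexanone 2-carboxylate carrying the methyl group anti to the three-membered ring.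

Key step: step 5

Remark on the chemistry: keto ester 9 is configurationally labile at C2 and partly enolised; it is drawn as the trans epimer, and this centre becomes sp2 in step 5.

Step 1
Reactants: 1 (E)-but-2-enal; 2 tert-butyl 3-oxobutanoate
Product: 5 (S)-5-methylcyclohex-2-en-1-one, via Michael adduct 3 (not isolated), via cyclohexenone tert-butyl ester 4 (not isolated)
Conditions: (R)-2-{bis[3,5-bis(trifluoromethyl)phenyl](trimethylsilyloxy)methyl}pyrrolidine (cat.), neat, rt; then TsOH·H2O (cat.), toluene, 80 °C
Reagents that add atoms: none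
Why: Iminium-ion organocatalysis (Michael addition, then aldol condensation and decarboxylation): the diarylprolinol silyl ether shields one face of the crotonaldehyde iminium ion, so the acetoacetate adds to the open face of the β-carbon and fixes the methyl-bearing centre (S with the R catalyst by the usual shielding model); acid then closes the ring by condensation of the methyl ketone onto the aldehyde and removes the tert-butyl ester as isobutene and CO2.

Step 2
Reactants: 5 (S)-5-methylcyclohex-2-en-1-one
Product: 6 (9R)-9-methyl-1,4-dioxaspiro[4.5]dec-7-ene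
Conditions: HOCH2CH2OH, TsOH·H2O (cat.), toluene, reflux, azeotropic removal of water
Reagents that add atoms: ethane-1,2-diol OCCO
Why: Deconjugative acetalisation under equilibrating acid catalysis: the dienol ether formed from the oxocarbenium ion is reprotonated at the α-carbon, which moves the alkene to the β,γ-position next to the methyl-bearing carbon; that carbon keeps its hydrogen, so the stereocentre is untouched (the descriptor changes by priority only).

Step 3
Reactants: 6 (9R)-9-methyl-1,4-dioxaspiro[4.5]dec-7-ene
Product: 8 (1R,5R,6S)-5-methylbicyclo[4.1.0]heptan-3-one, via cyclopropanated dioxolane 7 (not isolated)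
Conditions: Et2Zn, CH2I2, CH2Cl2, 0 °C to rt; then 1 M HCl, THF, rt
Reagents that add atoms: diiodomethane ICI; water O
Why: Simmons–Smith cyclopropanation (diethylzinc variant) followed by acetal hydrolysis: in the half-chair with the methyl group pseudo-equatorial the axial dioxolane oxygen lies on the face opposite to the methyl group and should guide the zinc carbenoid there, so both cyclopropane centres form anti to the methyl group with cis ring fusion from the stereospecific syn addition.

Step 4
Reactants: 8 (1R,5R,6S)-5-methylbicyclo[4.1.0]heptan-3-one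
Product: 9 ethyl (1S,2R,5R,6S)-5-methyl-3-oxobicyclo[4.1.0]heptane-2-carboxylate
Conditions: NaH, (EtO)2CO, THF, reflux; then cold dilute HCl
Reagents that add atoms: diethyl carbonate CCOC(=O)OCC
Why: Claisen-type C-acylation of the ketone enolate: the enolate towards the cyclopropane is conjugated with the three-membered ring, whereas acylation at C4 would place the ester beside the methyl-bearing carbon (3-methylcyclohexanone is acylated away from that carbon for the same reason), so the ester should enter at C2; C2 is epimerisable and of no consequence.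

Step 5
Reactants: 9 ethyl (1S,2R,5R,6S)-5-methyl-3-oxobicyclo[4.1.0]heptane-2-carboxylate; 10 tert-butyldimethyl(prop-2-yn-1-yloxy)silane
Product: 11 ethyl (1S,2Z,7R,8S)-3-({[tert-butyl(dimethyl)silyl]oxy}methyl)-7-methyl-5-oxobicyclo[6.1.0]non-2-ene-2-carboxylate
Conditions: [ReBr(CO)3(thf)]2 (cat.), BnNC (cat.), toluene, 50 °C
Reagents that add atoms: none
Why: Monovalent rhenium turns the β-keto ester into a rhenium enolate whose carbon g (C2) adds across the coordinated alkyne at the internal carbon h, the metal ending on the terminal carbon i; the alkenyl–rhenium then adds to the ring ketone a (4-exo-trig) to give a fused cyclobutenolate, and retro-aldol cleavage of the old a–g bond releases an ester-stabilised dienolate that is protonated at i. The closest known reaction is the [ReBr(CO)3(thf)]2/isocyanide-catalysed insertion of terminal alkynes into the keto–α-carbon bond of cyclic β-keto esters, which turns six-membered rings into eight-membered ones. The eight-membered ring is thus closed by two-carbon ring expansion through the transient four-membered ring and not by end-to-end cyclisation. No stereocentre is created, and the methyl and cyclopropane centres are neither deprotonated nor cleaved, since the cyclopropylcarbinyl enolate and carbanion intermediates are stabilised by the ester and should not open the three-membered ring. The step needs Markovnikov regioselectivity and exclusive a–g cleavage: the terminal alkyne secures the first because its substituted carbon takes the nucleophile, the ester secures the second because only g can leave as a stabilised carbanion, and the cis ring alkene forces ester and CH2OSi onto the same side.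

Step 6
Reactants: 11 ethyl (1S,2Z,7R,8S)-3-({[tert-butyl(dimethyl)silyl]oxy}methyl)-7-methyl-5-oxobicyclo[6.1.0]non-2-ene-2-carboxylate
Product: 13 (2S,4S,5R)-5-methyl-11-oxatricyclo[7.3.0.0^{2,4}]dodec-1(9)-ene-7,12-dione, via hydroxy ester 12 (not isolated)
Conditions: 2 M HCl, THF, rt
Reagents that add atoms: none
Why: Acidic desilylation followed by lactonisation (intramolecular transesterification): the freed allylic alcohol is held cis to the ester on the ring alkene and closes the butenolide with loss of ethanol; no stereocentre is involved.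

Step 7
Reactants: 14 (E)-but-2-en-1-ol
Product: 15 (E)-but-2-en-1-yl methyl carbonate
Conditions: ClCO2Me, pyridine, CH2Cl2, 0 °C
Reagents that add atoms: methyl chloroformate COC(Cl)=O
Why: O-acylation of a primary allylic alcohol with a chloroformate (carbonate formation); the alkene geometry is unchanged.

Step 8
Reactants: 13 (2S,4S,5R)-5-methyl-11-oxatricyclo[7.3.0.0^{2,4}]dodec-1(9)-ene-7,12-dione; 15 (E)-but-2-en-1-yl methyl carbonate
Product: 16 (2S,4S,5R,8S)-8-[(2R)-but-3-en-2-yl]-5-methyl-11-oxatricyclo[7.3.0.0^{2,4}]dodec-1(9)-ene-7,12-dione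
Conditions: [Ir(cod)Cl]2 (cat.), binaphthol-derived N,N-bis(1-phenylethyl)phosphoramidite (cat., antipode chosen for the R methine), TBD (cat.), THF, rt
Reagents that add atoms: none
Why: Iridium-catalysed branched-selective allylic alkylation of a stabilised enolate (cyclometalated monovalent iridium phosphoramidite): methoxide released from the carbonate deprotonates C8, which is α to the ketone and vinylogous to the lactone, and the enolate attacks the substituted allyl terminus so that the ligand sets the R methine; C8 should come out S because the ring folds away from the cyclopropane CH2 to keep the methyl group outside, leaving only the outer face open to the electrophile and making the same epimer the more stable one on equilibration.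

Step 9
Reactants: 16 (2S,4S,5R,8S)-8-[(2R)-but-3-en-2-yl]-5-methyl-11-oxatricyclo[7.3.0.0^{2,4}]dodec-1(9)-ene-7,12-dione
Product: 17 (2S,4S,5R,7R,8S)-8-[(2R)-but-3-en-2-yl]-7-hydroxy-5-methyl-11-oxatricyclo[7.3.0.0^{2,4}]dodec-1(9)-en-12-one
Conditions: LiBH(s-Bu)3, THF, −78 °C; aq. NH4Cl
Reagents that add atoms: none
Why: Ketone reduction under steric approach control (Felkin–Anh sense): the bulky hydride should attack anti to the vinylic ring carbon C9 on the adjacent stereocentre, on the face of the small C8 hydrogen, which places the hydroxyl cis to the side chain (7R); the tetrasubstituted butenolide and the terminal alkene should not react at this temperature.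

Step 10
Reactants: 17 (2S,4S,5R,7R,8S)-8-[(2R)-but-3-en-2-yl]-7-hydroxy-5-methyl-11-oxatricyclo[7.3.0.0^{2,4}]dodec-1(9)-en-12-one
Product: 18 (2S,4S,5R,7R,8S)-8-[(2R)-but-3-en-2-yl]-5-methyl-12-oxo-11-oxatricyclo[7.3.0.0^{2,4}]dodec-1(9)-en-7-yl acetate
Conditions: Ac2O, pyridine, DMAP (cat.), CH2Cl2, rt
Reagents that add atoms: acetic anhydride CC(=O)OC(C)=O
Why: DMAP-catalysed esterification of the secondary alcohol with retention at the carbinol carbon.

Step 11
Reactants: 18 (2S,4S,5R,7R,8S)-8-[(2R)-but-3-en-2-yl]-5-methyl-12-oxo-11-oxatricyclo[7.3.0.0^{2,4}]dodec-1(9)-en-7-yl acetate; 19 1-bromo-2-methylprop-1-ene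
Product: 21 (2S,4S,5R,7R,8S)-5-methyl-8-[(2R)-6-methylhept-5-en-2-yl]-12-oxo-11-oxatricyclo[7.3.0.0^{2,4}]dodec-1(9)-en-7-yl acetate, via B-alkyl-9-BBN adduct 20 (not isolated)
Conditions: 9-BBN, THF, 0 °C to rt; then 19, Pd(dppf)Cl2 (cat.), AsPh3, Cs2CO3, DMF/H2O, rt
Reagents that add atoms: none
Why: Anti-Markovnikov hydroboration of the only unhindered alkene, then B-alkyl Suzuki–Miyaura coupling with the vinyl bromide through a zerovalent palladium cycle; acetate, lactone and the tetrasubstituted alkene should be inert, and no stereocentre is affected.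

Step 12
Reactants: 21 (2S,4S,5R,7R,8S)-5-methyl-8-[(2R)-6-methylhept-5-en-2-yl]-12-oxo-11-oxatricyclo[7.3.0.0^{2,4}]dodec-1(9)-en-7-yl acetate
Product: 22 (2S,4S,5R,7R,8S)-8-[(2R,4E)-6-hydroperoxy-6-methylhept-4-en-2-yl]-5-methyl-12-oxo-11-oxatricyclo[7.3.0.0^{2,4}]dodec-1(9)-en-7-yl acetate
Conditions: O2, 5,10,15,20-tetraphenylporphyrin (cat.), visible light, CH2Cl2, 0 °C
Reagents that add atoms: dioxygen O=O
Why: Schenck ene reaction: singlet oxygen attacks only the electron-rich trisubstituted alkene (the butenolide alkene is electron-poor), and abstraction of an allylic CH2 hydrogen on the more crowded side shifts the double bond into the chain as E with OOH on the tertiary carbon; the isomer from methyl hydrogen abstraction is an expected co-product to be removed by chromatography, and no reductive work-up is used so that the hydroperoxide is kept.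

**Compound list**

1 | (E)-but-2-enal | C/C=C/C=O | starting material
2 | tert-butyl 3-oxobutanoate | CC(=O)CC(=O)OC(C)(C)C | starting material
3 | tert-butyl (3S)-2-acetyl-3-methyl-5-oxopentanoate (C2 epimers) | CC(=O)C(C(=O)OC(C)(C)C)[C@@H](C)CC=O | intermediate
4 | tert-butyl (6S)-6-methyl-2-oxocyclohex-3-ene-1-carboxylate (C1 epimers) | O=C1C=CC[C@H](C)C1C(=O)OC(C)(C)C | intermediate
5 | (S)-5-methylcyclohex-2-en-1-one | O=C1C[C@@H](C)CC=C1 | intermediate
6 | (9R)-9-methyl-1,4-dioxaspiro[4.5]dec-7-ene | O1CCOC12C[C@@H](C)C=CC2 | intermediate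
7 | (1R,5R,6S)-5-methylspiro[bicyclo[4.1.0]heptane-3,2'-[1,3]dioxolane] | O1CCOC12C[C@@H](C)[C@@H]3C[C@@H]3C2 | intermediate
8 | (1R,5R,6S)-5-methylbicyclo[4.1.0]heptan-3-one | O=C1C[C@@H](C)[C@@H]2C[C@@H]2C1 | intermediate
9 | ethyl (1S,2R,5R,6S)-5-methyl-3-oxobicyclo[4.1.0]heptane-2-carboxylate | O=C1C[C@@H](C)[C@@H]2C[C@@H]2[C@H]1C(=O)OCC | intermediate
10 | tert-butyldimethyl(prop-2-yn-1-yloxy)silane | C#CCO[Si](C)(C)C(C)(C)C | starting material
11 | ethyl (1S,2Z,7R,8S)-3-({[tert-butyl(dimethyl)silyl]oxy}methyl)-7-methyl-5-oxobicyclo[6.1.0]non-2-ene-2-carboxylate | O=C1C[C@@H](C)[C@@H]2C[C@@H]2/C(C(=O)OCC)=C(CO[Si](C)(C)C(C)(C)C)\C1 | intermediate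
12 | ethyl (1S,2Z,7R,8S)-3-(hydroxymethyl)-7-methyl-5-oxobicyclo[6.1.0]non-2-ene-2-carboxylate | O=C1C[C@@H](C)[C@@H]2C[C@@H]2/C(C(=O)OCC)=C(CO)\C1 | intermediate
13 | (2S,4S,5R)-5-methyl-11-oxatricyclo[7.3.0.0^{2,4}]dodec-1(9)-ene-7,12-dione | O=C1C[C@@H](C)[C@@H]2C[C@@H]2C2=C(COC2=O)C1 | intermediate
14 | (E)-but-2-en-1-ol | C/C=C/CO | starting material
15 | (E)-but-2-en-1-yl methyl carbonate | C/C=C/COC(=O)OC | intermediate
16 | (2S,4S,5R,8S)-8-[(2R)-but-3-en-2-yl]-5-methyl-11-oxatricyclo[7.3.0.0^{2,4}]dodec-1(9)-ene-7,12-dione | O=C1C[C@@H](C)[C@@H]2C[C@@H]2C2=C(COC2=O)[C@@H]1[C@H](C)C=C | intermediate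
17 | (2S,4S,5R,7R,8S)-8-[(2R)-but-3-en-2-yl]-7-hydroxy-5-methyl-11-oxatricyclo[7.3.0.0^{2,4}]dodec-1(9)-en-12-one | O[C@@H]1C[C@@H](C)[C@@H]2C[C@@H]2C2=C(COC2=O)[C@@H]1[C@H](C)C=C | intermediate
18 | (2S,4S,5R,7R,8S)-8-[(2R)-but-3-en-2-yl]-5-methyl-12-oxo-11-oxatricyclo[7.3.0.0^{2,4}]dodec-1(9)-en-7-yl acetate | CC(=O)O[C@@H]1C[C@@H](C)[C@@H]2C[C@@H]2C2=C(COC2=O)[C@@H]1[C@H](C)C=C | intermediate
19 | 1-bromo-2-methylprop-1-ene | CC(C)=CBr | starting material
20 | (2S,4S,5R,7R,8S)-8-[(2R)-4-(9-borabicyclo[3.3.1]nonan-9-yl)butan-2-yl]-5-methyl-12-oxo-11-oxatricyclo[7.3.0.0^{2,4}]dodec-1(9)-en-7-yl acetate | CC(=O)O[C@@H]1C[C@@H](C)[C@@H]2C[C@@H]2C2=C(COC2=O)[C@@H]1[C@H](C)CCB1C2CCCC1CCC2 | intermediate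
21 | (2S,4S,5R,7R,8S)-5-methyl-8-[(2R)-6-methylhept-5-en-2-yl]-12-oxo-11-oxatricyclo[7.3.0.0^{2,4}]dodec-1(9)-en-7-yl acetate | CC(=O)O[C@@H]1C[C@@H](C)[C@@H]2C[C@@H]2C2=C(COC2=O)[C@@H]1[C@H](C)CCC=C(C)C | intermediate
22 | (2S,4S,5R,7R,8S)-8-[(2R,4E)-6-hydroperoxy-6-methylhept-4-en-2-yl]-5-methyl-12-oxo-11-oxatricyclo[7.3.0.0^{2,4}]dodec-1(9)-en-7-yl acetate | CC(=O)O[C@@H]1C[C@@H](C)[C@@H]2C[C@@H]2C2=C(COC2=O)[C@@H]1[C@H](C)C/C=C/C(C)(C)OO | target

**Step count.** Total: 12 steps. Longest linear sequence: 11 steps (steps 1–6 and 8–12; step 7 prepares the carbonate).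

**Steps most likely to fail**

1. Step 8. Stereocontrol at the allylic carbon may erode through mismatch between the chiral ligand and the chiral enolate, or through the lower branched selectivity typical of methyl-substituted allyl electrophiles. The fallback sets out from 13 and returns to the route at 16, and moves the stereocontrol from the catalyst to the reagent. Commercial (R)-but-3-en-2-ol is converted with ClCO2Me and pyridine into (R)-but-3-en-2-yl methyl carbonate F1. The sodium enolate of 13 (NaH, THF) is then allylated with this carbonate under [Ir(cod)Cl]2 and P(OPh)3. With this achiral catalyst branched allylic carbonates are substituted with overall retention, so the R configuration of the reagent should be carried into the but-3-en-2-yl group of 16, with C8 again settling on the outer face.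

2. Step 5. The hindered rhenium enolate may stop at alkenylation of C2 without ring enlargement, or the insertion may be sluggish next to the cyclopropane. The fallback sets out from 9 and 10 and returns at 11 in two known operations. In(OTf)3-catalysed Markovnikov addition of the keto ester C–H across the alkyne (neat, heat) should give ethyl (1S,5R,6S)-2-(3-{[tert-butyl(dimethyl)silyl]oxy}prop-1-en-2-yl)-5-methyl-3-oxobicyclo[4.1.0]heptane-2-carboxylate F2, whose C2 configuration is immaterial. Irradiation of this β,γ-unsaturated ketone (about 300 nm, benzene) should then bring about the photochemical 1,3-acyl shift, moving the ketone carbon from C2 to the terminal alkene carbon and giving 11.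

3. Step 9. Hydride may be delivered to the other face of the flexible eight-membered ketone. The fallback sets out from 16 and returns at 17. The alcohol then obtained, (2S,4S,5R,7S,8S)-8-[(2R)-but-3-en-2-yl]-7-hydroxy-5-methyl-11-oxatricyclo[7.3.0.0^{2,4}]dodec-1(9)-en-12-one F3, is inverted by Mitsunobu esterification (PPh3, DIAD, 4-nitrobenzoic acid, THF) to (2S,4S,5R,7R,8S)-8-[(2R)-but-3-en-2-yl]-5-methyl-12-oxo-11-oxatricyclo[7.3.0.0^{2,4}]dodec-1(9)-en-7-yl 4-nitrobenzoate F4. Methanolysis (K2CO3, MeOH, 0 °C) then gives 17.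

**Further compounds**

F1 | step 8 | (R)-but-3-en-2-yl methyl carbonate | C=C[C@@H](C)OC(=O)OC
F2 | step 5 | ethyl (1S,5R,6S)-2-(3-{[tert-butyl(dimethyl)silyl]oxy}prop-1-en-2-yl)-5-methyl-3-oxobicyclo[4.1.0]heptane-2-carboxylate | O=C1C[C@@H](C)[C@@H]2C[C@@H]2C1(C(=O)OCC)C(=C)CO[Si](C)(C)C(C)(C)C
F3 | step 9 | (2S,4S,5R,7S,8S)-8-[(2R)-but-3-en-2-yl]-7-hydroxy-5-methyl-11-oxatricyclo[7.3.0.0^{2,4}]dodec-1(9)-en-12-one | O[C@H]1C[C@@H](C)[C@@H]2C[C@@H]2C2=C(COC2=O)[C@@H]1[C@H](C)C=C
F4 | step 9 | (2S,4S,5R,7R,8S)-8-[(2R)-but-3-en-2-yl]-5-methyl-12-oxo-11-oxatricyclo[7.3.0.0^{2,4}]dodec-1(9)-en-7-yl 4-nitrobenzoate | O=C(O[C@@H]1C[C@@H](C)[C@@H]2C[C@@H]2C2=C(COC2=O)[C@@H]1[C@H](C)C=C)c1ccc(cc1)[N+](=O)[O-]
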